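Geranyl stands throughout for (2E)-3,7-dimethylocta-2,6-dien-1-yl. Flavanone numbering (O1, C2, C3, C4, C4a, C5–C8, C8a; ring B primed; chain doubly primed) is used for all intermediates.

## Analysis of the target

The target 23 is a flavanone: a benzo ring (ring A) fused to a dihydropyran-4-one (ring C) that carries an aryl group (ring B) at C2. Ring A has a free hydroxyl at C5, hydrogen-bonded to the C4 carbonyl, and a methoxy group at C7. Ring B has methoxy groups at C3' and C4' and, at C2' next to the ring junction, a geranyl chain with two trisubstituted alkenes. C2 is the only stereocentre and is S. It is a benzylic ether carbon β to the ketone, so base can open ring C by a retro-oxa-Michael reaction to the achiral 2'-hydroxychalcone, and strong acid can ionise C2–O1 with help from the para methoxy group. The chain is sensitive to Brønsted and strong Lewis acids (cation–olefin cyclisation), to hydrogenation and to oxidants at the benzylic-allylic C1'' methylene. The hard points are to set C2 and keep it, to place the chain on the crowded C2' position, and to free one of four aryl methyl ethers at the end. The strategy rests on ring A: O1 and the C4 carbonyl sit on the neighbouring carbons C8a and C4a, and C4a is flanked by the C5 oxygen, which is the pattern a 3-alkoxyaryne produces when it takes a nucleophile at the remote carbon and an electrophile at the near one.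

## Retrosynthetic reasoning

The target 23 is traced to its C5 methyl ether 22 by cutting the C5 O–CH3 bond. Leaving this to the end lets ring A travel as a symmetrical dimethoxy unit, so its precursor has no regiochemical problem of its own. The C5 ether is the only one peri to the carbonyl and can be singled out by chelation. The forward step must cleave it without protonating the chain alkenes or ionising C2–O1.

In 22 the two bonds joining ring C to ring A, O1–C8a and C4a–C4, are cut together. This leads to 3,5-dimethoxybenzyne 19 and to the alkoxide 20 of a β-hydroxy ester. The cut is made here, and not at O1–C2 or C2–C1', because the stereocentre then sits on the nucleophile and its C–O bond is never broken, while one operation gives two skeletal bonds and ring C. The forward reaction must send the alkoxide to C8a only and must let the aryl anion 21 acylate before it is protonated. For that reason the hydroxyl of the hydroxy ester 17 is carried in as the trimethylsilyl ether 18, which releases 20 with fluoride and no proton donor. The aryne is released from the ortho-silylaryl triflate 6.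

Silyl ether 18 comes from hydroxy ester 17, and 17 from the auxiliary ester 16 by ester exchange. In 16 the C2–C3 bond is cut as an acetate aldol between aldehyde 13 and the dilithium enolate 15 of the chiral acetate 14. This is where C2 is set. The aldehyde cannot enolise, and the auxiliary adduct can be purified by crystallisation.

Aldehyde 13 is unmasked from acetal 12, in which the C2'–C1'' bond between ring B and the chain is cut. Geranyl bromide 9 brings the chain with its E alkene in place, and the bromine of acetal 8 (from bromoaldehyde 7) marks C2' without ambiguity. The forward step, through aryllithium 10 and arylcopper 11, must substitute at the primary allylic carbon.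

Triflate 6 is cut at the O–S and C–Si bonds. The silyl group is delivered from oxygen to carbon in silyl ether 3 by way of aryllithium 4 and phenoxide 5. Silyl ether 3 comes from bromophenol 2, and 2 from 3,5-dimethoxyphenol 1 by bromination ortho to the hydroxyl.

## Alternatives that were turned down

Alternative 1: Ring B is disconnected at C1'–C(alkyne), the later C2–C1' bond, and at C2'–C1''. The components are 3,4-dimethoxybenzyne A2, 3,3-diethoxyprop-1-yne A3 and geranyl chloride A4.
- Forward step: fluoride releases A2, the monovalent copper acetylide of A3 adds at C1' (remote from the C3' methoxy group), and the aryl copper at C2' is allylated by A4. The product is 1-(3,3-diethoxyprop-1-ynyl)-2-geranyl-3,4-dimethoxybenzene A1.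
- For: one step sets both carbon substituents of ring B, against three steps (4 to 6) in the chosen route, and no aldehyde protection is needed. On ring B economy this alternative is stronger.
- Against: the aryl copper must attack the primary end of a γ,γ-disubstituted allyl chloride without SN2' attack or loss of alkene geometry, while competing with protonation and with direct acetylide–allyl coupling. A1 also contains neither ring A, ring C nor the stereocentre. Acetal cleavage, union with ring A, oxidation and cyclisation would give a planar 2-arylchromen-4-one, so C2 would have to be made last by enantioselective reduction beside two chain alkenes.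
- Comparison: the chosen strategy buys the ring B pattern in 7 and uses its aryne step on ring C, where it closes a ring with the stereocentre already fixed.

Alternative 2: C4a–C4, C4–C3 and O1–C2 are cut. The components are 2-iodo-5-methoxyresorcinol A6, carbon monoxide A7 and 2-geranyl-3,4-dimethoxyphenylacetylene A8.
- Forward step: palladium-catalysed carbonylative coupling with an amine base, then 6-endo addition of a phenol oxygen to the ynone. The product is 2-(2-geranyl-3,4-dimethoxyphenyl)-5-hydroxy-7-methoxychromen-4-one A5, which asymmetric reduction of C2=C3 would convert into 23.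
- For: the ring construction is a known reaction type, which the chosen key step is not. A6 is symmetrical, the C5 hydroxyl appears free so no demethylation is needed, and the sequence from A8 is two steps. On precedent and step count this alternative is stronger.
- Against: the only stereocentre must be created last, on an electron-rich, chelated 5-hydroxyflavone. Hydrogenation catalysts able to reduce that double bond also threaten the chain alkenes and over-reduce to the flavan-4-ol, and hydride conjugate reductions are quenched by the phenol. A 5-exo closure to an aurone competes in the annulation, and A8 costs one more step from 13.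
- Comparison: the chosen strategy sets C2 early by an aldol and never subjects the chain to a reduction.

Alternative 3: C3–C4 and O1–C2 are cut as a [4+2] cycloaddition of an ortho-quinone methide. The components are 2-hydroxy-4,6-dimethoxybenzaldehyde A10, trimethyl orthoformate A11 and 2-geranyl-3,4-dimethoxystyrene A12.
- Forward step: a chiral BINOL-derived phosphoric acid generates the quinone methide and controls the addition. The product is cis-(2S)-2-(2-geranyl-3,4-dimethoxyphenyl)-4,5,7-trimethoxychroman A9.
- For: C2 is set catalytically in the ring-forming step, which is more direct than an auxiliary aldol followed by ester exchange.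
- Against: the cationic intermediate meets two nucleophilic chain alkenes that compete with a twisted, ortho-substituted styrene and can cyclise under acid. A9 has C4 at the wrong oxidation level, and its oxidation to the ketone must spare the C1'' methylene. The C5 ether must still be cleaved, and A12 needs one more step from 13.
- Comparison: the chosen key step delivers the C4 ketone directly under non-acidic conditions.

Key step: step 10

Assumptions:
- Compounds 1, 7, 9 and 14 are taken as purchasable.
- The (S) enantiomer of the chiral acetate is chosen because the (R) enantiomer is known to give (R)-β-hydroxy acids from aldehydes whose substituent outranks the acetate carbon.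
- The hydroxyl of 17 enters the annulation as its trimethylsilyl ether, since a free O–H would be expected to protonate the aryl anion and give only O-arylation.

## Route

Step 1
Reactants: 1 3,5-dimethoxyphenol
Product: 2 2-bromo-3,5-dimethoxyphenol
Conditions: NBS (1.0 equiv), CH2Cl2, −78 → 0 °C
Reagents that add atoms: N-bromosuccinimide, O=C1CCC(=O)N1Br
Why: Electrophilic aromatic bromination; C2 is activated by all three oxygens and occurs twice, and in a non-polar solvent at low temperature the hydrogen-bonded phenol should direct bromine ortho to the hydroxyl. Any para isomer is removed by chromatography.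

Step 2
Reactants: 2 2-bromo-3,5-dimethoxyphenol
Product: 3 (2-bromo-3,5-dimethoxyphenoxy)trimethylsilane
Conditions: HMDS (1.0 equiv), THF, 65 °C; evaporation
Reagents that add atoms: hexamethyldisilazane, C[Si](C)(C)N[Si](C)(C)C
Why: O-Silylation of a phenol with a silazane; ammonia is the only by-product, so the crude silyl ether can be used directly.

Step 3
Reactants: 3 (2-bromo-3,5-dimethoxyphenoxy)trimethylsilane
Product: 6 3,5-dimethoxy-2-(trimethylsilyl)phenyl trifluoromethanesulfonate, via aryllithium 4 (not isolated), via lithium phenoxide 5 (not isolated)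
Conditions: n-BuLi (1.1 equiv), THF, −100 → −78 °C; Tf2O (1.2 equiv), −100 → −78 °C; aq. NaHCO3
Reagents that add atoms: trifluoromethanesulfonic anhydride, O=S(=O)(OS(=O)(=O)C(F)(F)F)C(F)(F)F
Why: Bromine–lithium exchange followed by retro-Brook 1,3-migration of silicon from oxygen to carbon, then triflation of the phenoxide in the same flask; this is the standard access to ortho-silylaryl triflates.

Step 4
Reactants: 7 2-bromo-3,4-dimethoxybenzaldehyde
Product: 8 2-(2-bromo-3,4-dimethoxyphenyl)-1,3-dioxolane
Conditions: ethylene glycol (3 equiv), p-TsOH·H2O (cat.), toluene, reflux, Dean–Stark trap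
Reagents that add atoms: ethane-1,2-diol, OCCO
Why: Acid-catalysed acetalisation with azeotropic removal of water; the aldehyde is masked against the organolithium of step 5.

Step 5
Reactants: 8 2-(2-bromo-3,4-dimethoxyphenyl)-1,3-dioxolane; 9 geranyl bromide
Product: 12 2-(2-geranyl-3,4-dimethoxyphenyl)-1,3-dioxolane, via aryllithium 10 (not isolated), via arylcopper 11 (not isolated)
Conditions: n-BuLi (1.05 equiv), THF, −78 °C; CuBr·SMe2 (1.0 equiv), −78 → −40 °C; 9 (1.2 equiv), −78 °C → rt
Reagents that add atoms: none
Why: Bromine–lithium exchange and transmetalation to monovalent copper give a soft aryl nucleophile that should displace the primary allylic bromide directly (organocopper allylation, SN2), so the chain is joined at C1'' with the E alkene unchanged.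

Step 6
Reactants: 12 2-(2-geranyl-3,4-dimethoxyphenyl)-1,3-dioxolane
Product: 13 2-geranyl-3,4-dimethoxybenzaldehyde
Conditions: PPTS (cat.), acetone/H2O (9:1), 50 °C
Reagents that add atoms: water, O
Why: Acetal hydrolysis under weak acid; the acid is too weak to protonate the trisubstituted alkenes or to trigger a Prins cyclisation of the ortho-allyl aldehyde.

Step 7
Reactants: 13 2-geranyl-3,4-dimethoxybenzaldehyde; 14 (1S)-2-hydroxy-1,2,2-triphenylethyl acetate
Product: 16 (1S)-2-hydroxy-1,2,2-triphenylethyl (3S)-3-(2-geranyl-3,4-dimethoxyphenyl)-3-hydroxypropanoate, via dilithium enolate 15 (not isolated)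
Conditions: 14 (1.2 equiv), LiN(iPr)2 (2.4 equiv), THF, −78 → 0 °C; 13, −105 °C; aq. NH4Cl; recrystallisation
Reagents that add atoms: none
Why: Auxiliary-controlled acetate aldol addition; the doubly deprotonated triphenylglycol acetate should attack the Si face of the aldehyde and set the carbinol carbon (later C2) as S. The minor diastereomer is removed by crystallisation.

Step 8
Reactants: 16 (1S)-2-hydroxy-1,2,2-triphenylethyl (3S)-3-(2-geranyl-3,4-dimethoxyphenyl)-3-hydroxypropanoate
Product: 17 methyl (3S)-3-(2-geranyl-3,4-dimethoxyphenyl)-3-hydroxypropanoate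
Conditions: K2CO3 (cat.), MeOH, 0 °C → rt
Reagents that add atoms: methanol, CO
Why: Base-catalysed transesterification; it releases the methyl ester and the recoverable diol under conditions too mild for retro-aldol cleavage, and the bonds at the stereocentre are not touched.

Step 9
Reactants: 17 methyl (3S)-3-(2-geranyl-3,4-dimethoxyphenyl)-3-hydroxypropanoate
Product: 18 methyl (3S)-3-(2-geranyl-3,4-dimethoxyphenyl)-3-[(trimethylsilyl)oxy]propanoate
Conditions: TMSCl (1.3 equiv), imidazole (2.0 equiv), CH2Cl2, 0 °C; filtration through neutral alumina
Reagents that add atoms: chlorotrimethylsilane, C[Si](C)(C)Cl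
Why: Silylation of a secondary alcohol; it removes the O–H proton and turns the hydroxyl into a group from which fluoride sets the alkoxide free.

Step 10
Reactants: 18 methyl (3S)-3-(2-geranyl-3,4-dimethoxyphenyl)-3-[(trimethylsilyl)oxy]propanoate; 6 3,5-dimethoxy-2-(trimethylsilyl)phenyl trifluoromethanesulfonate
Product: 22 (2S)-2-(2-geranyl-3,4-dimethoxyphenyl)-5,7-dimethoxy-2,3-dihydro-4H-chromen-4-one, via 3,5-dimethoxybenzyne 19 (not isolated), via cesium alkoxide 20 (not isolated), via aryl cesium adduct 21 (not isolated)
Conditions: CsF (5 equiv), THF, 65 °C; 6 (2.0 equiv) added over 4 h; then H2O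
Reagents that add atoms: none
Why: Proposed new method: fluoride attacks silicon in 6 and in 18, which releases aryne 19 and, with no proton donor present, alkoxide 20. The alkoxide adds to the aryne carbon remote from the flanking C5 methoxy group, the more electrophilic terminus, so O1–C8a forms and the charge appears at C4a between two C–O bonds that stabilise it inductively (21). Carbanion 21 then attacks the ester carbonyl in a 6-exo-trig addition–elimination that forms C4a–C4, closes ring C and expels methoxide. The closest known reaction types are the fluoride-induced annulation of arynes with ortho-hydroxyaryl esters to xanthones, the insertion of arynes into the C–O bond of carboxylic acids that gives ortho-hydroxyaryl ketones and chroman-4-ones, and the insertion of arynes into the N–C(O) bond of NH β-lactams that gives 2,3-dihydroquinolin-4-ones; the alkoxide of an aliphatic β-hydroxy ester has not been used in this way. No stereocentre is formed, and because the C2–O bond is never broken the 2S configuration from step 7 is carried through. The step needs regioselectivity (oxygen at C8a, acyl at C4a), which the C5 methoxy group beside the triple bond secures. It also needs acyl transfer to outrun protonation of 21, which is served by the silyl ether, by THF in place of acetonitrile and by slow release of the aryne.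

Step 11
Reactants: 22 (2S)-2-(2-geranyl-3,4-dimethoxyphenyl)-5,7-dimethoxy-2,3-dihydro-4H-chromen-4-one
Product: 23 (2S)-2-(2-geranyl-3,4-dimethoxyphenyl)-5-hydroxy-7-methoxy-2,3-dihydro-4H-chromen-4-one
Conditions: MgI2·OEt2 (3 equiv), THF, 60 °C; then cold 0.5 M HCl
Reagents that add atoms: none
Why: Chelation-assisted demethylation of an ortho-methoxyaryl ketone; magnesium binds the C4 carbonyl and the C5 ether oxygen and iodide removes that methyl group by SN2, while the three unchelated ethers stay. No strong Brønsted acid is present during the reaction, so the chain alkenes and C2 should be unaffected.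

## Compound list

1 | 3,5-dimethoxyphenol | COc1cc(O)cc(OC)c1 | starting material
2 | 2-bromo-3,5-dimethoxyphenol | COc1cc(O)c(Br)c(OC)c1 | intermediate
3 | (2-bromo-3,5-dimethoxyphenoxy)trimethylsilane | COc1cc(O[Si](C)(C)C)c(Br)c(OC)c1 | intermediate
4 | [2,4-dimethoxy-6-(trimethylsilyloxy)phenyl]lithium (formed in the flask) | COc1cc(O[Si](C)(C)C)c([Li])c(OC)c1 | intermediate
5 | lithium 3,5-dimethoxy-2-(trimethylsilyl)phenolate (formed in the flask) | [Li+].COc1cc([O-])c([Si](C)(C)C)c(OC)c1 | intermediate
6 | 3,5-dimethoxy-2-(trimethylsilyl)phenyl trifluoromethanesulfonate | COc1cc(OC)c([Si](C)(C)C)c(OS(=O)(=O)C(F)(F)F)c1 | intermediate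
7 | 2-bromo-3,4-dimethoxybenzaldehyde | COc1ccc(C=O)c(Br)c1OC | starting material
8 | 2-(2-bromo-3,4-dimethoxyphenyl)-1,3-dioxolane | COc1ccc(C2OCCO2)c(Br)c1OC | intermediate
9 | geranyl bromide, (2E)-1-bromo-3,7-dimethylocta-2,6-diene | CC(C)=CCC/C(C)=C/CBr | starting material
10 | [6-(1,3-dioxolan-2-yl)-2,3-dimethoxyphenyl]lithium (formed in the flask) | COc1ccc(C2OCCO2)c([Li])c1OC | intermediate
11 | [6-(1,3-dioxolan-2-yl)-2,3-dimethoxyphenyl]copper (formed in the flask) | COc1ccc(C2OCCO2)c([Cu])c1OC | intermediate
12 | 2-{2-[(2E)-3,7-dimethylocta-2,6-dien-1-yl]-3,4-dimethoxyphenyl}-1,3-dioxolane | COc1ccc(C2OCCO2)c(C/C=C(\C)CCC=C(C)C)c1OC | intermediate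
13 | 2-[(2E)-3,7-dimethylocta-2,6-dien-1-yl]-3,4-dimethoxybenzaldehyde | COc1ccc(C=O)c(C/C=C(\C)CCC=C(C)C)c1OC | intermediate
14 | (1S)-2-hydroxy-1,2,2-triphenylethyl acetate | CC(=O)O[C@@H](c1ccccc1)C(O)(c1ccccc1)c1ccccc1 | starting material
15 | dilithium enolate of 14, dilithium (1S)-2-oxido-1,2,2-triphenylethyl ethen-1-olate-1-yl ether (formed in the flask) | [Li+].[Li+].C=C([O-])O[C@@H](c1ccccc1)C([O-])(c1ccccc1)c1ccccc1 | intermediate
16 | (1S)-2-hydroxy-1,2,2-triphenylethyl (3S)-3-{2-[(2E)-3,7-dimethylocta-2,6-dien-1-yl]-3,4-dimethoxyphenyl}-3-hydroxypropanoate | O[C@H](c1ccc(OC)c(OC)c1C/C=C(\C)CCC=C(C)C)CC(=O)O[C@@H](c1ccccc1)C(O)(c1ccccc1)c1ccccc1 | intermediate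
17 | methyl (3S)-3-{2-[(2E)-3,7-dimethylocta-2,6-dien-1-yl]-3,4-dimethoxyphenyl}-3-hydroxypropanoate | O[C@H](c1ccc(OC)c(OC)c1C/C=C(\C)CCC=C(C)C)CC(=O)OC | intermediate
18 | methyl (3S)-3-{2-[(2E)-3,7-dimethylocta-2,6-dien-1-yl]-3,4-dimethoxyphenyl}-3-[(trimethylsilyl)oxy]propanoate | C[Si](C)(C)O[C@H](c1ccc(OC)c(OC)c1C/C=C(\C)CCC=C(C)C)CC(=O)OC | intermediate
19 | 3,5-dimethoxybenzyne, 1,2-didehydro-3,5-dimethoxybenzene (formed in the flask) | COC1=CC#CC(OC)=C1 | intermediate
20 | cesium (1S)-1-{2-[(2E)-3,7-dimethylocta-2,6-dien-1-yl]-3,4-dimethoxyphenyl}-3-methoxy-3-oxopropan-1-olate (formed in the flask) | [Cs+].[O-][C@H](c1ccc(OC)c(OC)c1C/C=C(\C)CCC=C(C)C)CC(=O)OC | intermediate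
21 | cesium 2-{[(1S)-1-(2-geranyl-3,4-dimethoxyphenyl)-3-methoxy-3-oxopropyl]oxy}-4,6-dimethoxybenzen-1-ide (formed in the flask) | [Cs+].COc1cc(OC)[c-]c(O[C@H](c2ccc(OC)c(OC)c2C/C=C(\C)CCC=C(C)C)CC(=O)OC)c1 | intermediate
22 | (2S)-2-{2-[(2E)-3,7-dimethylocta-2,6-dien-1-yl]-3,4-dimethoxyphenyl}-5,7-dimethoxy-2,3-dihydro-4H-chromen-4-one | COc1cc(OC)c2c(c1)O[C@H](c1ccc(OC)c(OC)c1C/C=C(\C)CCC=C(C)C)CC2=O | intermediate
23 | (2S)-2-{2-[(2E)-3,7-dimethylocta-2,6-dien-1-yl]-3,4-dimethoxyphenyl}-5-hydroxy-7-methoxy-2,3-dihydro-4H-chromen-4-one | COc1cc(O)c2c(c1)O[C@H](c1ccc(OC)c(OC)c1C/C=C(\C)CCC=C(C)C)CC2=O | target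

## Step count and least certain steps

Total: 11 steps. Longest linear sequence: 8 steps (7 → 23 through steps 4 to 11); the aryne branch (steps 1 to 3) joins at step 10.

Step 10 (key step, beyond known chemistry). Three processes may defeat it.
- Proton transfer from the C3 methylene to the C4a carbanion, followed by β-elimination of the aryloxide, in place of acyl transfer. The carbanion is far more basic than the ester enolate and both sites are within reach.
- Retro-aldol cleavage of the free cesium alkoxide before it meets the aryne.
- Ring opening of the product by fluoride or methoxide (retro-oxa-Michael), which would erode the configuration at C2.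

The fallback uses the classical flavanone construction, sets out from 13 and returns at 22. Claisen–Schmidt condensation of 13 with purchased 1-(2-hydroxy-4,6-dimethoxyphenyl)ethanone (KOH, EtOH, rt) should give (E)-1-(2-hydroxy-4,6-dimethoxyphenyl)-3-(2-geranyl-3,4-dimethoxyphenyl)prop-2-en-1-one F1. Intramolecular oxa-Michael addition (NaOAc, EtOH, reflux) should then give racemic 2-(2-geranyl-3,4-dimethoxyphenyl)-5,7-dimethoxy-2,3-dihydro-4H-chromen-4-one F2. Preparative chromatography on a chiral stationary phase would deliver the 2S enantiomer 22. This gives up the stereocentre built in steps 7 to 9.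

Step 5. Substitution at the tertiary end of the allyl system (SN2'), loss of alkene geometry through an allylcopper species, or halogen–metal exchange between 10 and 9 with homocoupling may compete, because the nucleophile is flanked on both sides. The fallback forms the same bond by palladium catalysis, sets out from 7 and 9 and returns at 13, which also saves the acetal steps. Treatment of 9 with Bu3SnLi (THF, −78 °C) should give tributyl(geranyl)stannane F3, and Stille coupling of F3 with 7 (Pd(PPh3)4, zerovalent palladium, DMF, 90 °C) should give 13.

Step 7. Facial selectivity of the lithium enolate may be poor with this ortho-substituted aldehyde, and the adduct may not crystallise, so the diastereomers could be hard to separate. The fallback sets the stereocentre by reduction instead, sets out from 13 and returns at 17.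
- Addition of the lithium enolate of methyl acetate (LiN(iPr)2, THF, −78 °C) should give racemic methyl 3-(2-geranyl-3,4-dimethoxyphenyl)-3-hydroxypropanoate F4.
- Dess–Martin oxidation should give methyl 3-(2-geranyl-3,4-dimethoxyphenyl)-3-oxopropanoate F5.
- Noyori asymmetric transfer hydrogenation (RuCl[(S,S)-TsDPEN](p-cymene), HCO2H/Et3N) should give 17. It leaves the chain alkenes alone and is expected to give the S alcohol by analogy with simple aryl ketones.

Step 1. Bromination may go para to the hydroxyl (between the two methoxy groups) or twice, since all free positions are activated. The fallback places silicon by directed ortho-metalation, sets out from 1 and returns at 6.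
- Isopropyl isocyanate with catalytic Et3N should give 3,5-dimethoxyphenyl N-isopropylcarbamate F6.
- N-Silylation in the flask (TMSOTf, TMEDA), lithiation between the carbamate and a methoxy group (n-BuLi, −78 °C) and quenching with TMSCl should give 3,5-dimethoxy-2-(trimethylsilyl)phenyl N-isopropylcarbamate F7.
- Cleavage of the carbamate (DBU, Et2NH, MeCN, 40 °C) should release 3,5-dimethoxy-2-(trimethylsilyl)phenol F8, which is triflated in the same flask with PhNTf2 to give 6.

## Further compounds

F1 | step 10 | (E)-1-(2-hydroxy-4,6-dimethoxyphenyl)-3-{2-[(2E)-3,7-dimethylocta-2,6-dien-1-yl]-3,4-dimethoxyphenyl}prop-2-en-1-one | COc1cc(O)c(C(=O)/C=C/c2ccc(OC)c(OC)c2C/C=C(\C)CCC=C(C)C)c(OC)c1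
F2 | step 10 | racemic 2-{2-[(2E)-3,7-dimethylocta-2,6-dien-1-yl]-3,4-dimethoxyphenyl}-5,7-dimethoxy-2,3-dihydro-4H-chromen-4-one | COc1cc(OC)c2c(c1)OC(c1ccc(OC)c(OC)c1C/C=C(\C)CCC=C(C)C)CC2=O
F3 | step 5 | tributyl[(2E)-3,7-dimethylocta-2,6-dien-1-yl]stannane | CCCC[Sn](CCCC)(CCCC)C/C=C(\C)CCC=C(C)C
F4 | step 7 | racemic methyl 3-{2-[(2E)-3,7-dimethylocta-2,6-dien-1-yl]-3,4-dimethoxyphenyl}-3-hydroxypropanoate | COC(=O)CC(O)c1ccc(OC)c(OC)c1C/C=C(\C)CCC=C(C)C
F5 | step 7 | methyl 3-{2-[(2E)-3,7-dimethylocta-2,6-dien-1-yl]-3,4-dimethoxyphenyl}-3-oxopropanoate | COC(=O)CC(=O)c1ccc(OC)c(OC)c1C/C=C(\C)CCC=C(C)C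
F6 | step 1 | 3,5-dimethoxyphenyl N-(propan-2-yl)carbamate | CC(C)NC(=O)Oc1cc(OC)cc(OC)c1
F7 | step 1 | 3,5-dimethoxy-2-(trimethylsilyl)phenyl N-(propan-2-yl)carbamate | CC(C)NC(=O)Oc1cc(OC)cc(OC)c1[Si](C)(C)C
F8 | step 1 | 3,5-dimethoxy-2-(trimethylsilyl)phenol | COc1cc(O)c([Si](C)(C)C)c(OC)c1
A1 | alternative 1 | 1-(3,3-diethoxyprop-1-ynyl)-2-[(2E)-3,7-dimethylocta-2,6-dien-1-yl]-3,4-dimethoxybenzene | CCOC(OCC)C#Cc1ccc(OC)c(OC)c1C/C=C(\C)CCC=C(C)C
A2 | alternative 1 | 3,4-dimethoxybenzyne | COC1=C(OC)C#CC=C1
A3 | alternative 1 | 3,3-diethoxyprop-1-yne | C#CC(OCC)OCC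
A4 | alternative 1 | geranyl chloride, (2E)-1-chloro-3,7-dimethylocta-2,6-diene | CC(C)=CCC/C(C)=C/CCl
A5 | alternative 2 | 2-{2-[(2E)-3,7-dimethylocta-2,6-dien-1-yl]-3,4-dimethoxyphenyl}-5-hydroxy-7-methoxy-4H-chromen-4-one | COc1cc(O)c2c(c1)oc(-c1ccc(OC)c(OC)c1C/C=C(\C)CCC=C(C)C)cc2=O
A6 | alternative 2 | 2-iodo-5-methoxybenzene-1,3-diol | COc1cc(O)c(I)c(O)c1
A7 | alternative 2 | carbon monoxide | [C-]#[O+]
A8 | alternative 2 | 1-ethynyl-2-[(2E)-3,7-dimethylocta-2,6-dien-1-yl]-3,4-dimethoxybenzene | C#Cc1ccc(OC)c(OC)c1C/C=C(\C)CCC=C(C)C
A9 | alternative 3 | (2S,4S)-2-{2-[(2E)-3,7-dimethylocta-2,6-dien-1-yl]-3,4-dimethoxyphenyl}-4,5,7-trimethoxychroman (cis) | COc1cc(OC)c2c(c1)O[C@H](c1ccc(OC)c(OC)c1C/C=C(\C)CCC=C(C)C)C[C@@H]2OC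
A10 | alternative 3 | 2-hydroxy-4,6-dimethoxybenzaldehyde | COc1cc(O)c(C=O)c(OC)c1
A11 | alternative 3 | trimethyl orthoformate | COC(OC)OC
A12 | alternative 3 | 1-ethenyl-2-[(2E)-3,7-dimethylocta-2,6-dien-1-yl]-3,4-dimethoxybenzene | C=Cc1ccc(OC)c(OC)c1C/C=C(\C)CCC=C(C)C
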